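**Retrosynthetic overview**

- Feature: the single ring is a 2,3-dihydro-4H-pyran-4-one (O1, C2–C6) with oxygen on C2, C4 and C6. This alternating pattern is that of a poly-β-keto chain grown from a gondoyl starter. C2, the former acid carbon of gondoic acid, is the only carbon of that chain at the alcohol level and the only stereocentre (R).
- Last disconnections: the C5 carboxyl (decarboxylation), then O1–C6 and C5=C6 of the ring. The ring is closed last from an open δ-hydroxy-β-keto ester and N,N-dimethylacetamide dimethyl acetal, which supplies C6 and its methyl.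
- C2–H bond: ketoreductase reduction of the δ-carbonyl of the open-chain tert-butyl 3,5-dioxo ester; no ring exists at that stage.
- C2–C3 bond (ring numbering): acylation of the tert-butyl acetoacetate dianion with methyl gondoate.

Key step: step 3

Assumption: a ketoreductase of the short-chain dehydrogenase family that accepts the C19 chain and delivers the 5R alcohol is taken to be found by panel screening or by enlarging the alkyl pocket of a known 3,5-dioxo ester reductase; step 3 is written for such an enzyme.

**Route**

Step 1
Reactants: 1 gondoic acid ((Z)-icos-11-enoic acid)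
Product: 2 methyl (Z)-icos-11-enoate
Conditions: MeOH, H2SO4 (cat.), reflux
Reagents that add atoms: methanol, CO
Why: Fischer esterification in methanol as solvent drives the equilibrium to the methyl ester, and the isolated Z-alkene is inert to these conditions.

Step 2
Reactants: 2 methyl (Z)-icos-11-enoate; 3 tert-butyl acetoacetate
Product: 5 tert-butyl (Z)-3,5-dioxotetracos-15-enoate, via dilithium dianion of tert-butyl acetoacetate 4 (not isolated)
Conditions: LiN(i-Pr)2 (2.1 equiv per 3), THF, −78 to 0 °C; then 2 (0.45 equiv per 3), −78 to 0 °C; then 1 M HCl, 0 °C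
Reagents that add atoms: none
Why: Claisen-type γ-acylation of an acetoacetate dianion (Huckin–Weiler), in which the terminal carbanion of 4 attacks the ester carbonyl of 2 with loss of methoxide and the excess dianion takes up the proton of the more acidic triketone product so that 2 can be consumed fully.

Step 3
Reactants: 5 tert-butyl (Z)-3,5-dioxotetracos-15-enoate
Product: 6 tert-butyl (5R,15Z)-5-hydroxy-3-oxotetracos-15-enoate
Conditions: ketoreductase (R-selective short-chain dehydrogenase from screening), NADP+ (cat.), i-PrOH (15% v/v), potassium phosphate buffer pH 6.5, MgCl2 (1 mM), Triton X-100 (1%), 30 °C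
Reagents that add atoms: none
Why: In the enzyme–NADPH–substrate complex the C5 carbonyl is hydrogen-bonded to the catalytic serine and tyrosine and takes a hydride from C4 of the dihydronicotinamide on one face while the tyrosine protonates the oxygen, the cofactor being regenerated by the same enzyme from isopropanol. The closest known reaction type is the alcohol-dehydrogenase reduction of tert-butyl 3,5-dioxohexanoates, which stops at the 5-hydroxy-3-oxo ester. No ring closes in this step. The new stereocentre C5 (R) is controlled by the enzyme pocket alone, and the required sense is that of the β-ketoacyl reductases of fatty acid biosynthesis, which convert long-chain 3-oxoacyl groups into (R)-3-hydroxyacyl groups, so a channel for the C19 chain on the correct side of the carbonyl is a realistic demand. The step needs regioselectivity among the C1, C3 and C5 carbonyls and chemoselectivity against the C15 alkene: C5 is the only carbonyl flanked by an unfunctionalised alkyl chain, which anchors the substrate so that only C5 lies over the cofactor, the ester is no hydride acceptor, and an isolated alkene cannot take hydride from NADPH. The mono-reduced product is no longer a 1,3-diketone and should leave the site without a second reduction.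

Step 4
Reactants: 6 tert-butyl (5R,15Z)-5-hydroxy-3-oxotetracos-15-enoate; 7 N,N-dimethylacetamide dimethyl acetal
Product: 9 tert-butyl (2R)-6-methyl-2-[(10Z)-nonadec-10-en-1-yl]-4-oxo-3,4-dihydro-2H-pyran-5-carboxylate, via C2 dimethylaminoethylidene enaminone 8 (not isolated)
Conditions: 7 (1.3 equiv), PhMe, rt; then AcOH, 40 °C
Reagents that add atoms: none
Why: Knoevenagel-type condensation of the doubly activated C2 methylene with the amide acetal should give the push–pull enaminone 8, whose C5 hydroxyl then displaces dimethylamine at the enamine carbon by acid-assisted addition–elimination (6-endo closure of O1–C6), a known way from δ-hydroxy-β-keto esters to 5-carboxylated dihydropyranones that leaves the carbinol centre untouched.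

Step 5
Reactants: 9 tert-butyl (2R)-6-methyl-2-[(10Z)-nonadec-10-en-1-yl]-4-oxo-3,4-dihydro-2H-pyran-5-carboxylate
Product: 11 (2R)-6-methyl-2-[(10Z)-nonadec-10-en-1-yl]-2,3-dihydro-4H-pyran-4-one, via dihydropyranone-5-carboxylic acid 10 (not isolated)
Conditions: TFA/CH2Cl2 (1:4), 0 °C to rt; then evaporate, PhMe, 80 °C
Reagents that add atoms: none
Why: Acidolysis of the tert-butyl ester gives acid 10, a β-keto acid that is also a vinylogous carbonic acid; protonation at C5 gives the O1-stabilised oxocarbenium tautomer, which should lose CO2 on warming as chromone-3-carboxylic and 4-pyranone-3-carboxylic acids do, and the non-basic medium avoids the retro-oxa-Michael ring opening that would racemise C2.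

**Compound list**

1 | gondoic acid, (Z)-icos-11-enoic acid | CCCCCCCC/C=C\CCCCCCCCCC(=O)O | starting material
2 | methyl (Z)-icos-11-enoate | CCCCCCCC/C=C\CCCCCCCCCC(=O)OC | intermediate
3 | tert-butyl acetoacetate | CC(=O)CC(=O)OC(C)(C)C | starting material
4 | dilithium dianion of tert-butyl acetoacetate | [Li+].[Li+].C=C([O-])C=C([O-])OC(C)(C)C | intermediate
5 | tert-butyl (Z)-3,5-dioxotetracos-15-enoate | CCCCCCCC/C=C\CCCCCCCCCC(=O)CC(=O)CC(=O)OC(C)(C)C | intermediate
6 | tert-butyl (5R,15Z)-5-hydroxy-3-oxotetracos-15-enoate | CCCCCCCC/C=C\CCCCCCCCC[C@@H](O)CC(=O)CC(=O)OC(C)(C)C | intermediate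
7 | N,N-dimethylacetamide dimethyl acetal | COC(C)(OC)N(C)C | starting material
8 | tert-butyl (5R,15Z)-2-[1-(dimethylamino)ethylidene]-5-hydroxy-3-oxotetracos-15-enoate (enamine geometry not defined) | CCCCCCCC/C=C\CCCCCCCCC[C@@H](O)CC(=O)C(=C(C)N(C)C)C(=O)OC(C)(C)C | intermediate
9 | tert-butyl (2R)-6-methyl-2-[(10Z)-nonadec-10-en-1-yl]-4-oxo-3,4-dihydro-2H-pyran-5-carboxylate | CCCCCCCC/C=C\CCCCCCCCC[C@@H]1CC(=O)C(C(=O)OC(C)(C)C)=C(C)O1 | intermediate
10 | (2R)-6-methyl-2-[(10Z)-nonadec-10-en-1-yl]-4-oxo-3,4-dihydro-2H-pyran-5-carboxylic acid | CCCCCCCC/C=C\CCCCCCCCC[C@@H]1CC(=O)C(C(=O)O)=C(C)O1 | intermediate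
11 | (2R)-6-methyl-2-[(10Z)-nonadec-10-en-1-yl]-2,3-dihydro-4H-pyran-4-one | CCCCCCCC/C=C\CCCCCCCCC[C@@H]1CC(=O)C=C(C)O1 | target

**Step count and risks**

Total step count: 5. Longest linear sequence: 5 steps (1 to 11).

Steps most likely to fail:

1. Step 3. The enzyme may turn over the very lipophilic substrate too slowly, reduce the wrong carbonyl, or attack the wrong face. Fallback: from 1, activation with carbonyldiimidazole and reaction with KO2CCH2CO2Me/MgCl2/Et3N should give methyl (Z)-3-oxodocos-13-enoate F1. Hydrogenation of its β-keto ester carbonyl over RuCl2[(R)-BINAP] (divalent ruthenium) in MeOH at low H2 pressure should give methyl (3R,13Z)-3-hydroxydocos-13-enoate F2; such catalysts reduce β-keto esters by an ionic pathway and normally spare unactivated alkenes. Claisen condensation of F2 with excess LiCH2CO2t-Bu in THF at −40 °C should then deliver 6, where the route is rejoined.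

2. Step 5. Decarboxylation of the vinylic acid may stall, acid may open the ring with loss of configuration at C2, or trifluoroacetic acid may add to the alkene. Fallback: from 6, silylation (TBSCl, imidazole, DMF) should give tert-butyl (5R,15Z)-5-[(tert-butyldimethylsilyl)oxy]-3-oxotetracos-15-enoate F3. C-Acetylation at C2 with AcCl, MgCl2 and pyridine should give tert-butyl (5R,15Z)-2-acetyl-5-[(tert-butyldimethylsilyl)oxy]-3-oxotetracos-15-enoate F4. Brief TFA in CH2Cl2 cleaves the ester, and the resulting sp3 diacylacetic acid should lose CO2 readily to (6R,16Z)-6-[(tert-butyldimethylsilyl)oxy]pentacos-16-ene-2,4-dione F5. Aqueous HF in MeCN should free (6R,16Z)-6-hydroxypentacos-16-ene-2,4-dione F6, which catalytic TsOH in CH2Cl2 should cyclodehydrate to 11. This path also bypasses step 4.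

3. Step 2. Proton transfer from the product to the dianion may stop the acylation short, and the triketone may cyclise to a 4-hydroxy-2-pyranone on work-up. Fallback: from 2, reduction with i-Bu2AlH in CH2Cl2 at −78 °C should give (Z)-icos-11-enal F7. Aldol addition of dianion 4 (made as in step 2) to this far more electrophilic aldehyde should give racemic tert-butyl (Z)-5-hydroxy-3-oxotetracos-15-enoate F8. Dess–Martin periodinane oxidation of its carbinol should return 5, where the route is rejoined.

**Further compounds**

F1 | step 3 | methyl (Z)-3-oxodocos-13-enoate | CCCCCCCC/C=C\CCCCCCCCCC(=O)CC(=O)OC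
F2 | step 3 | methyl (3R,13Z)-3-hydroxydocos-13-enoate | CCCCCCCC/C=C\CCCCCCCCC[C@@H](O)CC(=O)OC
F3 | step 5 | tert-butyl (5R,15Z)-5-[(tert-butyldimethylsilyl)oxy]-3-oxotetracos-15-enoate | CCCCCCCC/C=C\CCCCCCCCC[C@@H](O[Si](C)(C)C(C)(C)C)CC(=O)CC(=O)OC(C)(C)C
F4 | step 5 | tert-butyl (5R,15Z)-2-acetyl-5-[(tert-butyldimethylsilyl)oxy]-3-oxotetracos-15-enoate | CCCCCCCC/C=C\CCCCCCCCC[C@@H](O[Si](C)(C)C(C)(C)C)CC(=O)C(C(C)=O)C(=O)OC(C)(C)C
F5 | step 5 | (6R,16Z)-6-[(tert-butyldimethylsilyl)oxy]pentacos-16-ene-2,4-dione | CCCCCCCC/C=C\CCCCCCCCC[C@@H](O[Si](C)(C)C(C)(C)C)CC(=O)CC(C)=O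
F6 | step 5 | (6R,16Z)-6-hydroxypentacos-16-ene-2,4-dione | CCCCCCCC/C=C\CCCCCCCCC[C@@H](O)CC(=O)CC(C)=O
F7 | step 2 | (Z)-icos-11-enal | CCCCCCCC/C=C\CCCCCCCCCC=O
F8 | step 2 | tert-butyl (Z)-5-hydroxy-3-oxotetracos-15-enoate (racemic) | CCCCCCCC/C=C\CCCCCCCCCC(O)CC(=O)CC(=O)OC(C)(C)C
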